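**Plan**
1. Retrosynthesis first removes the 8-methoxy oxygen (C8–O, installed late, para to the 5-hydroxyl), then opens ring C of the 5,7-di-O-benzyl flavone 17 at O1–C8a, C4a–C4 and O1–C2.
2. This leaves a ring A aryne and an arylpropiolic acid carrying ring B and C2–C4. The cut is possible because C8a and C4a are adjacent ring A carbons bearing O1 and the C4 carbonyl, and the 5-oxygen next to C4a polarizes a C4a–C8a aryne.
3. Forward: phloroglucinol becomes silylaryl triflate 10 (ring A), the ethynylarene is carboxylated to acid 14 (ring B), and ring C closes in step 6. C8 is then oxygenated by 5-O-debenzylation, Elbs oxidation, 8-O-methylation and hydrogenolysis.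
4. The target is achiral, with no stereocentre and no stereogenic double bond, so only regiocontrol is needed.

Key step: step 6

Remark: flavone numbering is used (O1, C2, C3, C4, C4a, C5 to C8, C8a; ring B primed). C8 stays unsubstituted until after ring closure, because an aryne with oxygen on both flanks would lose its directional bias.

**Step 1**
Reactants: 1 phloroglucinol; 2 benzyl bromide
Product: 3 3,5-bis(benzyloxy)phenol
Conditions: BnBr (2.0 equiv), K2CO3, DMF, 0 °C to rt
Reagents that add atoms: benzyl bromide (2), BrCc1ccccc1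
Why: Williamson etherification of the threefold-symmetric triphenol with two equivalents of benzyl bromide should give the bis-ether as the main O-alkylated component of a statistical mixture, from which mono-ether, tris-ether and C-benzylated material are removed by chromatography.

**Step 2**
Reactants: 3 3,5-bis(benzyloxy)phenol
Product: 4 3,5-bis(benzyloxy)phenyl N-isopropylcarbamate
Conditions: i-PrNCO (1.5 equiv), Et3N (0.2 equiv), CH2Cl2, rt
Reagents that add atoms: isopropyl isocyanate, CC(C)N=C=O
Why: Amine-catalysed addition of the phenol to the isocyanate (carbamoylation) installs an N-isopropyl carbamate, a strong ortho-directing group that can later be removed under mild basic conditions.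

**Step 3**
Reactants: 4 3,5-bis(benzyloxy)phenyl N-isopropylcarbamate
Product: 8 3,5-bis(benzyloxy)-2-(trimethylsilyl)phenyl N-isopropylcarbamate, via N-silyl carbamate 5 (not isolated), via aryllithium 6 (not isolated), via bis-silyl carbamate 7 (not isolated)
Conditions: TMSOTf (1.1 equiv), TMEDA, Et2O, rt; then n-BuLi (2.2 equiv), TMEDA, −78 °C; TMSCl, −78 °C to rt; aq NaHSO4
Reagents that add atoms: chlorotrimethylsilane, C[Si](C)(C)Cl
Why: Directed ortho-metalation: once the N–H is masked in the flask as N-silyl carbamate 5, the carbamate and the flanking benzyloxy group should together direct n-BuLi/TMEDA to C2 (equivalent to C6 by symmetry) faster than to the benzylic methylenes or to C4 at −78 °C, Me3SiCl traps aryllithium 6, and the acidic work-up hydrolyses only the N–Si bond of 7.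

**Step 4**
Reactants: 8 3,5-bis(benzyloxy)-2-(trimethylsilyl)phenyl N-isopropylcarbamate
Product: 10 3,5-bis(benzyloxy)-2-(trimethylsilyl)phenyl trifluoromethanesulfonate, via silylphenol 9 (not isolated)
Conditions: DBU (1.5 equiv), Et2NH (1.2 equiv), MeCN, 40 °C; then PhNTf2 (1.5 equiv), rt
Reagents that add atoms: N-phenylbis(trifluoromethanesulfonimide), O=S(=O)(N(c1ccccc1)S(=O)(=O)C(F)(F)F)C(F)(F)F
Why: DBU removes the carbamate N–H and triggers E1cB loss of isopropyl isocyanate, which Et2NH scavenges as a urea, and the phenoxide of 9 is then sulfonylated in the same pot by PhNTf2 (carbamate cleavage followed by phenol triflation), mild conditions that should spare the aryl–silicon bond and the benzyl ethers.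

**Step 5**
Reactants: 11 5-ethynyl-1,2,3-trimethoxybenzene
Product: 14 3-(3,4,5-trimethoxyphenyl)prop-2-ynoic acid, via lithium acetylide 12 (not isolated), via lithium propiolate 13 (not isolated)
Conditions: n-BuLi (1.1 equiv), THF, −78 °C; CO2, −78 °C to rt; aq HCl
Reagents that add atoms: carbon dioxide, O=C=O
Why: Deprotonation of the terminal alkyne followed by carboxylation of the lithium acetylide with CO2 is the standard preparation of arylpropiolic acids, and the methyl ethers are inert to it.

**Step 6**
Reactants: 10 3,5-bis(benzyloxy)-2-(trimethylsilyl)phenyl trifluoromethanesulfonate; 14 3-(3,4,5-trimethoxyphenyl)prop-2-ynoic acid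
Product: 17 5,7-bis(benzyloxy)-2-(3,4,5-trimethoxyphenyl)-4H-chromen-4-one, via aryne 15 (not isolated), via hydroxyaryl ynone 16 (not isolated)
Conditions: 10 (1.5 equiv), CsF (4 equiv), THF, 125 °C, sealed tube
Reagents that add atoms: none
Why: Fluoride removes the silyl group and triflate departs, releasing 3,5-bis(benzyloxy)benzyne 15, whose triple bond (the future C4a–C8a bond) has an oxygen-bearing carbon (the future C5) on one flank only. The cesium carboxylate of 14 should add through oxygen to the aryne carbon remote from that benzyloxy group (future C8a), because the distorted aryne places the developing negative charge at C4a, next to the inductively withdrawing C5–O bond. The aryl anion then attacks the adjacent ester carbonyl and the four-membered alkoxide collapses (an anionic Fries-type 1,3 O-to-C acyl shift) to the phenoxide of ynone 16, so that O1–C8a and C4a–C4 arise by net insertion into the acid C–O bond; this is the known aryne insertion into carboxylic acids, which with arylpropiolic acids runs on to flavones. The phenoxide closes ring C by 6-endo-dig oxa-Michael addition to the alkyne carbon bearing ring B (O1–C2), and protonation at C3 gives the pyranone. No stereocentre is formed; the step needs the right orientation of aryne addition, secured by the single alkoxy flank at C5 with hydrogen at C8, and acyl transfer ahead of protonation of the aryl anion, which the high temperature in THF and the slow fluoride-limited release of aryne should favour. Closure at C2 rather than 5-exo closure to an aurone is expected for a phenoxide in an aprotic medium.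

**Step 7**
Reactants: 17 5,7-bis(benzyloxy)-2-(3,4,5-trimethoxyphenyl)-4H-chromen-4-one
Product: 19 7-(benzyloxy)-5-hydroxy-2-(3,4,5-trimethoxyphenyl)-4H-chromen-4-one, via magnesium phenoxide 18 (not isolated)
Conditions: MgBr2·OEt2 (3 equiv), toluene–Et2O, 80 °C; aq HCl
Reagents that add atoms: none
Why: Chelation-controlled ether cleavage: Mg bridges the C4 carbonyl and the peri 5-oxygen so that bromide removes that benzyl group alone, whereas the 7-benzyl ether and the three methyl ethers cannot chelate and should stay (selective debenzylation ortho to a carbonyl by MgBr2).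

**Step 8**
Reactants: 19 7-(benzyloxy)-5-hydroxy-2-(3,4,5-trimethoxyphenyl)-4H-chromen-4-one
Product: 21 7-(benzyloxy)-5,8-dihydroxy-2-(3,4,5-trimethoxyphenyl)-4H-chromen-4-one, via potassium aryl sulfate 20 (not isolated)
Conditions: K2S2O8 (1.5 equiv), aq KOH, pyridine, 15 °C to rt; then aq HCl, Na2SO3, 80 °C
Reagents that add atoms: potassium peroxodisulfate, [K+].[K+].[O-]S(=O)(=O)OOS(=O)(=O)[O-]
Why: Elbs persulfate oxidation: the 5-phenoxide attacks peroxodisulfate through its para carbon C8 to give aryl sulfate 20, which hot dilute acid hydrolyses to the quinol with Na2SO3 present as antioxidant, the classical conversion of 7-O-protected 5-hydroxyflavones into 5,8-dihydroxyflavones.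

**Step 9**
Reactants: 21 7-(benzyloxy)-5,8-dihydroxy-2-(3,4,5-trimethoxyphenyl)-4H-chromen-4-one
Product: 22 7-(benzyloxy)-5-hydroxy-8-methoxy-2-(3,4,5-trimethoxyphenyl)-4H-chromen-4-one
Conditions: Me2SO4 (1.05 equiv), K2CO3, acetone, reflux, N2
Reagents that add atoms: dimethyl sulfate, COS(=O)(=O)OC
Why: Williamson O-methylation with one equivalent of Me2SO4 should take the 8-hydroxyl only, since the 5-hydroxyl is locked in a hydrogen bond to the C4 carbonyl and is much less nucleophilic, the usual basis for partial methylation of 5-hydroxyflavones.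

**Step 10**
Reactants: 22 7-(benzyloxy)-5-hydroxy-8-methoxy-2-(3,4,5-trimethoxyphenyl)-4H-chromen-4-one
Product: 23 5,7-dihydroxy-8-methoxy-2-(3,4,5-trimethoxyphenyl)-4H-chromen-4-one (3',4',5'-trimethoxywogonin)
Conditions: H2 (1 atm), 10% Pd/C, EtOAc–MeOH, rt
Reagents that add atoms: none
Why: Hydrogenolysis of the aryl benzyl ether over Pd/C at atmospheric pressure is far faster than reduction of the conjugated pyranone double bond and leaves the methyl ethers untouched, delivering the target.

**Compound list**
1 | phloroglucinol (benzene-1,3,5-triol) | Oc1cc(O)cc(O)c1 | starting material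
2 | benzyl bromide | BrCc1ccccc1 | starting material
3 | 3,5-bis(benzyloxy)phenol | Oc1cc(OCc2ccccc2)cc(OCc2ccccc2)c1 | intermediate
4 | 3,5-bis(benzyloxy)phenyl N-isopropylcarbamate | CC(C)NC(=O)Oc1cc(OCc2ccccc2)cc(OCc2ccccc2)c1 | intermediate
5 | 3,5-bis(benzyloxy)phenyl N-isopropyl-N-(trimethylsilyl)carbamate (formed in the flask) | CC(C)N([Si](C)(C)C)C(=O)Oc1cc(OCc2ccccc2)cc(OCc2ccccc2)c1 | intermediate
6 | 2-lithio derivative of 5 (aryllithium, formed in the flask) | CC(C)N([Si](C)(C)C)C(=O)Oc1cc(OCc2ccccc2)cc(OCc2ccccc2)c1[Li] | intermediate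
7 | 3,5-bis(benzyloxy)-2-(trimethylsilyl)phenyl N-isopropyl-N-(trimethylsilyl)carbamate (formed in the flask) | CC(C)N([Si](C)(C)C)C(=O)Oc1cc(OCc2ccccc2)cc(OCc2ccccc2)c1[Si](C)(C)C | intermediate
8 | 3,5-bis(benzyloxy)-2-(trimethylsilyl)phenyl N-isopropylcarbamate | CC(C)NC(=O)Oc1cc(OCc2ccccc2)cc(OCc2ccccc2)c1[Si](C)(C)C | intermediate
9 | 3,5-bis(benzyloxy)-2-(trimethylsilyl)phenol (present as its DBU salt, formed in the flask) | C[Si](C)(C)c1c(O)cc(OCc2ccccc2)cc1OCc1ccccc1 | intermediate
10 | 3,5-bis(benzyloxy)-2-(trimethylsilyl)phenyl trifluoromethanesulfonate | C[Si](C)(C)c1c(OCc2ccccc2)cc(OCc2ccccc2)cc1OS(=O)(=O)C(F)(F)F | intermediate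
11 | 5-ethynyl-1,2,3-trimethoxybenzene | C#Cc1cc(OC)c(OC)c(OC)c1 | starting material
12 | lithium (3,4,5-trimethoxyphenyl)acetylide (formed in the flask) | [Li]C#Cc1cc(OC)c(OC)c(OC)c1 | intermediate
13 | lithium 3-(3,4,5-trimethoxyphenyl)prop-2-ynoate (formed in the flask) | [Li+].[O-]C(=O)C#Cc1cc(OC)c(OC)c(OC)c1 | intermediate
14 | 3-(3,4,5-trimethoxyphenyl)prop-2-ynoic acid | COc1cc(C#CC(=O)O)cc(OC)c1OC | intermediate
15 | 3,5-bis(benzyloxy)benzyne (formed in the flask) | C1(OCc2ccccc2)=CC(OCc2ccccc2)=CC#C1 | intermediate
16 | 1-[2,4-bis(benzyloxy)-6-hydroxyphenyl]-3-(3,4,5-trimethoxyphenyl)prop-2-yn-1-one (present as its cesium phenoxide, formed in the flask) | COc1cc(C#CC(=O)c2c(O)cc(OCc3ccccc3)cc2OCc2ccccc2)cc(OC)c1OC | intermediate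
17 | 5,7-bis(benzyloxy)-2-(3,4,5-trimethoxyphenyl)-4H-chromen-4-one | COc1cc(-c2cc(=O)c3c(OCc4ccccc4)cc(OCc4ccccc4)cc3o2)cc(OC)c1OC | intermediate
18 | bromomagnesium 5-phenoxide of 19 (chelate, formed in the flask) | COc1cc(-c2cc(=O)c3c(O[Mg]Br)cc(OCc4ccccc4)cc3o2)cc(OC)c1OC | intermediate
19 | 7-(benzyloxy)-5-hydroxy-2-(3,4,5-trimethoxyphenyl)-4H-chromen-4-one | COc1cc(-c2cc(=O)c3c(O)cc(OCc4ccccc4)cc3o2)cc(OC)c1OC | intermediate
20 | potassium 7-(benzyloxy)-5-hydroxy-4-oxo-2-(3,4,5-trimethoxyphenyl)-4H-chromen-8-yl sulfate (formed in the flask) | COc1cc(-c2cc(=O)c3c(O)cc(OCc4ccccc4)c(OS(=O)(=O)[O-])c3o2)cc(OC)c1OC.[K+] | intermediate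
21 | 7-(benzyloxy)-5,8-dihydroxy-2-(3,4,5-trimethoxyphenyl)-4H-chromen-4-one | COc1cc(-c2cc(=O)c3c(O)cc(OCc4ccccc4)c(O)c3o2)cc(OC)c1OC | intermediate
22 | 7-(benzyloxy)-5-hydroxy-8-methoxy-2-(3,4,5-trimethoxyphenyl)-4H-chromen-4-one | COc1cc(-c2cc(=O)c3c(O)cc(OCc4ccccc4)c(OC)c3o2)cc(OC)c1OC | intermediate
23 | 5,7-dihydroxy-8-methoxy-2-(3,4,5-trimethoxyphenyl)-4H-chromen-4-one (3',4',5'-trimethoxywogonin) | COc1cc(-c2cc(=O)c3c(O)cc(O)c(OC)c3o2)cc(OC)c1OC | target

**Step count**
Total: 10 steps. Longest linear sequence: 9 steps (steps 1 to 4, then 6 to 10); step 5 is a one-step branch.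

**Steps most likely to fail**

Step 6. The aryl anion may be protonated by the acid before the acyl group migrates, so that only O-arylation occurs; the propiolic acid may also decarboxylate at 125 °C, or the sense of addition to the aryne may erode. The fallback sets out from silyl carbamate 8 and builds ring C by palladium-catalysed carbonylation instead. Ipso-iododesilylation of 8 with ICl (CH2Cl2, 0 °C) should give 3,5-bis(benzyloxy)-2-iodophenyl N-isopropylcarbamate F1. Cleavage of the carbamate with DBU/Et2NH in MeCN at 40 °C then gives 3,5-bis(benzyloxy)-2-iodophenol F2. Carbonylative Sonogashira coupling of F2 with alkyne 11 (PdCl2(PPh3)2, CO, Et2NH, DMF, 80 to 120 °C) passes through ynone 16, which the amine cyclizes in the 6-endo sense. The fallback comes back to the route at flavone 17.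

Step 3. Deprotonation may occur at a benzylic methylene and lead to Wittig rearrangement, metalation may occur at C4 between the two ether oxygens, or isocyanate may be lost from incompletely N-silylated carbamate. The fallback sets out from phenol 3 and replaces deprotonation by halogen–metal exchange. Amine-catalysed ortho-bromination (NBS, catalytic i-Pr2NH, CH2Cl2, 0 °C) should give 3,5-bis(benzyloxy)-2-bromophenol F3. O-Silylation with HMDS (THF, 70 °C) gives [3,5-bis(benzyloxy)-2-bromophenoxy]trimethylsilane F4. Bromine–lithium exchange with n-BuLi in THF at −100 to −78 °C is followed by 1,3 O-to-C silyl migration (retro-Brook rearrangement) to the lithium salt of silylphenol 9. Trapping with Tf2O brings the fallback back to the route at triflate 10, bypassing steps 2 to 4.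

Step 8. Conversion may be low, the electron-rich quinol may be oxidized further, or the pyranone may open in alkali. The fallback sets out from flavone 17 and bypasses steps 7 to 9. Electrophilic iodination of the fully alkylated ring A (NIS, catalytic TFA, CH2Cl2) is expected at C8 and should give 5,7-bis(benzyloxy)-8-iodo-2-(3,4,5-trimethoxyphenyl)-4H-chromen-4-one F5. Ullmann-type methoxylation (NaOMe, CuBr, MeOH–DMF, 100 °C) gives 5,7-bis(benzyloxy)-8-methoxy-2-(3,4,5-trimethoxyphenyl)-4H-chromen-4-one F6. Hydrogenolysis of both benzyl ethers (H2, 10% Pd/C, EtOAc–MeOH) comes back to the route at target 23.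

**Further compounds**
F1 | step 6 | 3,5-bis(benzyloxy)-2-iodophenyl N-isopropylcarbamate | CC(C)NC(=O)Oc1cc(OCc2ccccc2)cc(OCc2ccccc2)c1I
F2 | step 6 | 3,5-bis(benzyloxy)-2-iodophenol | Oc1cc(OCc2ccccc2)cc(OCc2ccccc2)c1I
F3 | step 3 | 3,5-bis(benzyloxy)-2-bromophenol | Oc1cc(OCc2ccccc2)cc(OCc2ccccc2)c1Br
F4 | step 3 | [3,5-bis(benzyloxy)-2-bromophenoxy]trimethylsilane | C[Si](C)(C)Oc1cc(OCc2ccccc2)cc(OCc2ccccc2)c1Br
F5 | step 8 | 5,7-bis(benzyloxy)-8-iodo-2-(3,4,5-trimethoxyphenyl)-4H-chromen-4-one | COc1cc(-c2cc(=O)c3c(OCc4ccccc4)cc(OCc4ccccc4)c(I)c3o2)cc(OC)c1OC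
F6 | step 8 | 5,7-bis(benzyloxy)-8-methoxy-2-(3,4,5-trimethoxyphenyl)-4H-chromen-4-one | COc1cc(-c2cc(=O)c3c(OCc4ccccc4)cc(OCc4ccccc4)c(OC)c3o2)cc(OC)c1OC
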